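**Strategy.** Ring A is disconnected at C4a–C5 and C8–C8a: the four contiguous oxygenated carbons C5–C8 are the four carbons of a squarate, while C4a and C8a are C3 and C2 of a finished 6-aryl-4-pyranone (ring C with ring B attached). The key step exploits exactly this feature: heating a 4-hydroxy-4-(pyranon-3-yl)cyclobutenone opens the four-membered ring to a dienylketene that closes onto the pyranone C2–H, forming C8–C8a and delivering ring A as a 5,8-hydroquinone in one operation. The precursor already carries methoxy on the future C6 and tert-butoxy on the future C7, so the single free hydroxyl of the target is marked before ring A exists.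

Key step: step 6

Remark: compound 3 is written as its diketo tautomer, although it should exist mainly as the chelated enol. Dimethyl squarate 5 is taken as a purchasable starting material (it is one step from squaric acid).

**Step 1**
Reactants: 1 (E)-4-(dimethylamino)but-3-en-2-one; 2 4-methoxybenzoyl chloride
Product: 3 (E)-5-(dimethylamino)-1-(4-methoxyphenyl)pent-4-ene-1,3-dione
Conditions: LiN(SiMe3)2 (2.2 equiv) added to 1 + 2, THF, −78 °C; AcOH quench
Reagents that add atoms: none
Why: Claisen-type C-acylation of the methyl-derived lithium enolate of the vinylogous amide (the only enolisable site of 1) is a standard entry to 5-aminopent-4-ene-1,3-diones, and the second equivalent of base stores the product as its chelated enolate, which prevents double acylation.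

**Step 2**
Reactants: 3 (E)-5-(dimethylamino)-1-(4-methoxyphenyl)pent-4-ene-1,3-dione
Product: 4 5-iodo-2-(4-methoxyphenyl)-4H-pyran-4-one
Conditions: iodine (1.5 equiv), CHCl3, 20 °C; aq Na2S2O3
Reagents that add atoms: iodine, [I][I]
Why: Iodine attacks the nucleophilic α-carbon of the enaminone, the enol oxygen closes onto the resulting iminium carbon and dimethylamine is expelled (the iodocyclisation of hydroxy enaminones routinely used for 3-iodochromones), so the connectivity of 3 places the halogen on the pyranone carbon remote from the aryl group and no choice between C3 and C5 of a finished pyranone arises.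

**Step 3**
Reactants: 5 3,4-dimethoxycyclobut-3-ene-1,2-dione (dimethyl squarate)
Product: 7 silver 2-methoxy-3,4-dioxocyclobut-1-en-1-olate (silver methyl squarate), via potassium methyl squarate 6 (not isolated)
Conditions: KOH (1.0 equiv), MeOH–H2O, 0 °C; then AgNO3 (1.0 equiv), H2O, 20 °C, dark; filter, dry in vacuo
Reagents that add atoms: potassium hydroxide, [K+].[OH-]; silver nitrate, [Ag+].[O-][N+](=O)[O-]
Why: Hydroxide replaces one methoxy group by addition–elimination at the vinylogous ester carbon and the reaction should stop there because the squarate monoanion is no longer electrophilic; salt metathesis then precipitates the sparingly soluble silver salt.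

**Step 4**
Reactants: 7 silver 2-methoxy-3,4-dioxocyclobut-1-en-1-olate
Product: 8 3-tert-butoxy-4-methoxycyclobut-3-ene-1,2-dione (tert-butyl methyl squarate)
Conditions: t-BuCl (5 equiv), Et2O, 4 Å molecular sieves, 20 °C, dark
Reagents that add atoms: 2-chloro-2-methylpropane, CC(C)(C)Cl
Why: Silver-assisted ionisation of tert-butyl chloride and capture of the cation by a squarate oxygen (SN1 O-alkylation of a silver salt, the way di-tert-butyl squarate is made) runs under neutral conditions that the acid-labile product tolerates, and alkylation at either oxygen flanking the methoxy carbon gives the same vicinal diester.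

**Step 5**
Reactants: 4 5-iodo-2-(4-methoxyphenyl)-4H-pyran-4-one; 8 3-tert-butoxy-4-methoxycyclobut-3-ene-1,2-dione
Product: 10 racemic 2-tert-butoxy-4-hydroxy-3-methoxy-4-[6-(4-methoxyphenyl)-4-oxo-4H-pyran-3-yl]cyclobut-2-en-1-one, via pyranonylmagnesium chloride 9 (not isolated)
Conditions: i-PrMgCl·LiCl (1.0 equiv), THF, −78 °C, 20 min; cannulate into 8 (1.2 equiv), THF, −78 → −40 °C; aq NH4Cl
Reagents that add atoms: none
Why: Iodine–magnesium exchange of the electron-poor alkenyl iodide is fast at −78 °C and the resulting Grignard reagent adds 1,2 to a squarate carbonyl as aryl and alkenyl metals generally do; the tert-butoxy group shields the carbonyl on its own side, so attack is expected at the carbonyl flanked by the methoxy carbon (OMe then sits beside the carbinol carbon and Ot-Bu beside the remaining C=O), and the new quaternary carbinol centre is formed as a racemate without control because it becomes sp2 in step 6.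

**Step 6**
Reactants: 10 racemic 2-tert-butoxy-4-hydroxy-3-methoxy-4-[6-(4-methoxyphenyl)-4-oxo-4H-pyran-3-yl]cyclobut-2-en-1-one
Product: 13 7-tert-butoxy-5,8-dihydroxy-6-methoxy-2-(4-methoxyphenyl)-4H-chromen-4-one, via dienylketene 11 (not isolated), via cyclohexadienone 12 (not isolated)
Conditions: PhMe (degassed), 110 °C, Ar
Reagents that add atoms: none
Why: Heating opens the cyclobutenone by four-electron conrotatory cleavage of the C1–C4 bond with the hydroxyl turning outward (donor torquoselectivity), which places the pyranonyl group cis to the ketene in dienylketene 11. The ketene carbon and the pyranone C2–H carbon then join in a six-electron disrotatory electrocyclisation of the 1,3,5-triene, the mode by which ring A is closed (new bond C8–C8a, cyclohexadienone 12), and enolisation of the C8a–H aromatises ring A to hydroquinone 13. The closest known reaction is the thermal ring expansion of 4-aryl- and 4-alkenyl-4-hydroxycyclobutenones to hydroquinones (Moore rearrangement), used here with a 4-oxopyran-3-yl group as the alkenyl partner. No stereocentre has to be controlled: the carbinol centre of 10 becomes sp2 and the C8a centre of 12 disappears on tautomerisation. The step needs closure on carbon and not lactonisation of the enol hydroxyl onto the ketene, which outward rotation of the hydroxyl secures, and closure at the right pyranone carbon, which is certain because the attached carbon has only one C=C partner. The order of the oxygen substituents is already written into 10 (OMe beside the carbinol carbon becomes C6–OMe, Ot-Bu beside the carbonyl becomes C7–Ot-Bu), and neutral, oxygen-free conditions should spare the tert-butyl ether and the hydroquinone.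

**Step 7**
Reactants: 13 7-tert-butoxy-5,8-dihydroxy-6-methoxy-2-(4-methoxyphenyl)-4H-chromen-4-one (crude, kept under Ar)
Product: 14 7-tert-butoxy-5,6,8-trimethoxy-2-(4-methoxyphenyl)-4H-chromen-4-one
Conditions: Me2SO4 (6 equiv), K2CO3 (8 equiv), acetone (degassed), 56 °C, Ar
Reagents that add atoms: dimethyl sulfate, COS(=O)(=O)OC
Why: Williamson O-methylation of both phenols under standard flavone conditions (excess reagent and reflux for the hydrogen-bonded 5-OH); the aryl tert-butyl ether is inert to carbonate, and exclusion of oxygen should keep the hydroquinone from going to the 5,8-quinone.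

**Step 8**
Reactants: 14 7-tert-butoxy-5,6,8-trimethoxy-2-(4-methoxyphenyl)-4H-chromen-4-one
Product: 15 7-hydroxy-5,6,8-trimethoxy-2-(4-methoxyphenyl)-4H-chromen-4-one (7-hydroxy-4',5,6,8-tetramethoxyflavone)
Conditions: CF3CO2H–CH2Cl2 (1:4), 0 → 20 °C
Reagents that add atoms: none
Why: Acidolysis of the aryl tert-butyl ether (SN1/E1 loss of the tert-butyl cation as isobutene) should be selective because aryl methyl ethers and the pyranone are stable to CF3CO2H and ring A has no free position for re-alkylation.

**Compound list**
1 | (E)-4-(dimethylamino)but-3-en-2-one | CC(=O)/C=C/N(C)C | starting material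
2 | 4-methoxybenzoyl chloride | COc1ccc(cc1)C(Cl)=O | starting material
3 | (E)-5-(dimethylamino)-1-(4-methoxyphenyl)pent-4-ene-1,3-dione | COc1ccc(cc1)C(=O)CC(=O)/C=C/N(C)C | intermediate
4 | 5-iodo-2-(4-methoxyphenyl)-4H-pyran-4-one | O=c1cc(-c2ccc(OC)cc2)occ1I | intermediate
5 | 3,4-dimethoxycyclobut-3-ene-1,2-dione | COC1=C(OC)C(=O)C1=O | starting material
6 | potassium 2-methoxy-3,4-dioxocyclobut-1-en-1-olate | [K+].COC1=C([O-])C(=O)C1=O | intermediate
7 | silver 2-methoxy-3,4-dioxocyclobut-1-en-1-olate | [Ag+].COC1=C([O-])C(=O)C1=O | intermediate
8 | 3-tert-butoxy-4-methoxycyclobut-3-ene-1,2-dione | COC1=C(OC(C)(C)C)C(=O)C1=O | intermediate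
9 | chloro[6-(4-methoxyphenyl)-4-oxo-4H-pyran-3-yl]magnesium (LiCl complex) | O=c1cc(-c2ccc(OC)cc2)occ1[Mg]Cl | intermediate
10 | racemic 2-tert-butoxy-4-hydroxy-3-methoxy-4-[6-(4-methoxyphenyl)-4-oxo-4H-pyran-3-yl]cyclobut-2-en-1-one | COC1=C(OC(C)(C)C)C(=O)C1(O)c1coc(-c2ccc(OC)cc2)cc1=O | intermediate
11 | (Z)-2-tert-butoxy-4-hydroxy-3-methoxy-4-[6-(4-methoxyphenyl)-4-oxo-4H-pyran-3-yl]buta-1,3-dien-1-one | O=C=C(OC(C)(C)C)/C(OC)=C(/O)c1coc(-c2ccc(OC)cc2)cc1=O | intermediate
12 | racemic 7-tert-butoxy-5-hydroxy-6-methoxy-2-(4-methoxyphenyl)-8aH-chromene-4,8-dione | COC1=C(OC(C)(C)C)C(=O)C2OC(=CC(=O)C2=C1O)c1ccc(OC)cc1 | intermediate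
13 | 7-tert-butoxy-5,8-dihydroxy-6-methoxy-2-(4-methoxyphenyl)-4H-chromen-4-one | COc1ccc(-c2cc(=O)c3c(O)c(OC)c(OC(C)(C)C)c(O)c3o2)cc1 | intermediate
14 | 7-tert-butoxy-5,6,8-trimethoxy-2-(4-methoxyphenyl)-4H-chromen-4-one | COc1ccc(-c2cc(=O)c3c(OC)c(OC)c(OC(C)(C)C)c(OC)c3o2)cc1 | intermediate
15 | 7-hydroxy-5,6,8-trimethoxy-2-(4-methoxyphenyl)-4H-chromen-4-one | COc1ccc(-c2cc(=O)c3c(OC)c(OC)c(O)c(OC)c3o2)cc1 | target

**Total step count:** 8. **Longest linear sequence:** 6 steps (steps 1, 2, 5, 6, 7, 8; the squarate branch 3, 4, 5, 6, 7, 8 is equally long).

**Steps most likely to fail**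

Step 5. The magnesiated pyranone may collapse by β-elimination with opening of ring C, or add to a second pyranone, before it meets 8. Isopropylmagnesium chloride may also add to C6 of 4, and part of the reagent may attack the carbonyl beside the tert-butoxy carbon. The fallback sets out from 4 and comes back at 10. Direct insertion of zinc (Zn dust, LiCl, THF, 25 °C) into the carbon–iodine bond should give iodo[6-(4-methoxyphenyl)-4-oxo-4H-pyran-3-yl]zinc F1, an organometal that is far less basic and not prone to elimination at ambient temperature. Its 1,2-addition to the strained, reactive carbonyl of 8 is then promoted with MgCl2 (the Lewis-acid-accelerated addition of organozinc halides to ketones), and neutral work-up should give 10. The slower and bulkier zinc reagent should, if anything, discriminate more sharply between the two carbonyls.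

Step 6. The enol hydroxyl of the dienylketene may add to the ketene and give a butenolide if closure onto the electron-poor pyranone double bond is slow. Isobutene may be lost on prolonged heating, and the hydroquinone may oxidise to the 5,8-quinone during isolation. The fallback sets out from 10 and comes back at 14, replacing steps 6 and 7. The tertiary hydroxyl is silylated (Me3SiOTf, Et3N, CH2Cl2, −78 °C) to racemic 2-tert-butoxy-3-methoxy-4-[6-(4-methoxyphenyl)-4-oxo-4H-pyran-3-yl]-4-(trimethylsilyloxy)cyclobut-2-en-1-one F2. Thermolysis of such 4-silyloxycyclobutenones in toluene at 110 °C is a known variant of the ring expansion; it cannot lactonise and should give 7-tert-butoxy-8-hydroxy-6-methoxy-2-(4-methoxyphenyl)-5-(trimethylsilyloxy)-4H-chromen-4-one F3 (silyl migration to O8 would be harmless, since both isomers converge). Without liberating the free hydroquinone, CsF and MeI in DMF should cleave the aryl silyl ether and methylate both oxygens to give 14.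

Step 2. Ring closure of 3 may outrun iodination once acid accumulates, or iodine may attack the central carbon of the diketone, so that non-iodinated pyranone or mixtures result. The fallback sets out from 1 and comes back at 4; it fixes the halogen on carbon before the diketone exists. Iodine and Et3N in CH2Cl2 should convert 1 into (Z)-4-(dimethylamino)-3-iodobut-3-en-2-one F4 (α-iodination of an enaminone). Acylation of its lithium enolate with 2 under the conditions of step 1 should give (Z)-5-(dimethylamino)-4-iodo-1-(4-methoxyphenyl)pent-4-ene-1,3-dione F5. Cyclocondensation promoted by CF3CO2H, with loss of dimethylamine, then closes the pyranone to 4.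

**Further compounds**
F1 | step 5 | iodo[6-(4-methoxyphenyl)-4-oxo-4H-pyran-3-yl]zinc | O=c1cc(-c2ccc(OC)cc2)occ1[Zn]I
F2 | step 6 | racemic 2-tert-butoxy-3-methoxy-4-[6-(4-methoxyphenyl)-4-oxo-4H-pyran-3-yl]-4-(trimethylsilyloxy)cyclobut-2-en-1-one | COC1=C(OC(C)(C)C)C(=O)C1(O[Si](C)(C)C)c1coc(-c2ccc(OC)cc2)cc1=O
F3 | step 6 | 7-tert-butoxy-8-hydroxy-6-methoxy-2-(4-methoxyphenyl)-5-(trimethylsilyloxy)-4H-chromen-4-one | COc1ccc(-c2cc(=O)c3c(O[Si](C)(C)C)c(OC)c(OC(C)(C)C)c(O)c3o2)cc1
F4 | step 2 | (Z)-4-(dimethylamino)-3-iodobut-3-en-2-one | CN(C)/C=C(\I)C(C)=O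
F5 | step 2 | (Z)-5-(dimethylamino)-4-iodo-1-(4-methoxyphenyl)pent-4-ene-1,3-dione | CN(C)/C=C(\I)C(=O)CC(=O)c1ccc(OC)cc1
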